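**Assumption:** (2S)-naringenin is bought as the single natural (S)-enantiomer (ee checked by chiral HPLC), and tert-butyl 2-methylbut-3-en-2-yl carbonate is bought as a catalogue reagent.

## Retrosynthetic overview

1. Target 14 ⇐ MOM ether 13. The furan, the only ring made in the route, comes from cyclodehydration of lactol 12 (a phenol with an ortho CH2CHO group).
2. The phenol and the C-prenyl group of 12 ⇐ aromatic Claisen [3,3] shift of the tertiary allyl aryl ether 9; its CH2CHO arm ⇐ oxidative cleavage of a first C-prenyl group (in 7).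
3. The first C-prenyl group (6) ⇐ aromatic Claisen shift of ether 4. Both ethers ⇐ Pd-catalysed O-tert-prenylation with carbonate 3.
4. Rings A, B, C and the C2 stereocentre come intact from (2S)-naringenin 1, with 7-OH masked as MOM (2). Ring order: A/B/C bought, furan formed last.

## Route

**Step 1**
Reactants: 1 (2S)-naringenin
Product: 2 (2S)-5-hydroxy-2-(4-hydroxyphenyl)-7-(methoxymethoxy)chroman-4-one
Conditions: MOMCl (1.05 eq), i-Pr2NEt (1.2 eq), DMF, 0 °C → rt
Reagents that add atoms: chloromethyl methyl ether (MOMCl), COCCl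
Why: Williamson-type O-alkylation is selective for the most acidic phenol (7-OH, para to C=O), the 5-OH is chelated and the 4'-OH is less acidic; the amine base is too weak to open the flavanone, so C2 stays (S).

**Step 2**
Reactants: 2 (2S)-5-hydroxy-2-(4-hydroxyphenyl)-7-(methoxymethoxy)chroman-4-one; 3 tert-butyl 2-methylbut-3-en-2-yl carbonate
Product: 4 (2S)-5-hydroxy-7-(methoxymethoxy)-2-[4-(2-methylbut-3-en-2-yloxy)phenyl]chroman-4-one
Conditions: 3 (1.5 eq), Pd(PPh3)4 (5 mol%), THF, 0 °C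
Reagents that add atoms: none
Why: Tsuji–Trost decarboxylative O-allylation, in which the phenoxide attacks the substituted terminus of the 1,1-dimethyl-π-allyl-Pd complex to give the tertiary ether as kinetic product at 0 °C; the chelated 5-OH does not react and C2 is untouched.

**Step 3**
Reactants: 4 (2S)-5-hydroxy-7-(methoxymethoxy)-2-[4-(2-methylbut-3-en-2-yloxy)phenyl]chroman-4-one
Product: 6 (2S)-5-hydroxy-2-[4-hydroxy-3-(3-methylbut-2-en-1-yl)phenyl]-7-(methoxymethoxy)chroman-4-one, via Claisen dienone 5 (not isolated)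
Conditions: toluene, 110 °C (sealed tube), 12 h
Reagents that add atoms: none
Why: Aromatic Claisen [3,3] rearrangement, accelerated by the gem-dimethyl group, forms the C3'–C bond (both ortho positions are equivalent) and dienone 5 tautomerises to the phenol; neutral conditions leave C2 untouched.

**Step 4**
Reactants: 6 (2S)-5-hydroxy-2-[4-hydroxy-3-(3-methylbut-2-en-1-yl)phenyl]-7-(methoxymethoxy)chroman-4-one; 3 tert-butyl 2-methylbut-3-en-2-yl carbonate
Product: 7 (2S)-5-hydroxy-7-(methoxymethoxy)-2-[3-(3-methylbut-2-en-1-yl)-4-(2-methylbut-3-en-2-yloxy)phenyl]chroman-4-one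
Conditions: 3 (1.5 eq), Pd(PPh3)4 (5 mol%), THF, 0 °C
Reagents that add atoms: none
Why: Same Tsuji–Trost O-tert-prenylation on the only non-chelated phenol; one ortho substituent is tolerated and no stereocentre is touched.

**Step 5**
Reactants: 7 (2S)-5-hydroxy-7-(methoxymethoxy)-2-[3-(3-methylbut-2-en-1-yl)-4-(2-methylbut-3-en-2-yloxy)phenyl]chroman-4-one
Product: 9 2-{5-[(2S)-5-hydroxy-7-(methoxymethoxy)-4-oxochroman-2-yl]-2-(2-methylbut-3-en-2-yloxy)phenyl}acetaldehyde, via vicinal diol 8 (not isolated)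
Conditions: OsO4 (2 mol%), NMO (1.1 eq), acetone/H2O 5:1, 0 °C; then NaIO4 (1.5 eq), pH 7 phosphate buffer, 0 °C → rt
Reagents that add atoms: osmium tetroxide, O=[Os](=O)(=O)=O (catalytic oxygen-transfer agent); N-methylmorpholine N-oxide, C[N+]1([O-])CCOCC1 (stoichiometric oxygen source)
Why: Upjohn dihydroxylation followed by Malaprade glycol cleavage; OsO4 prefers the electron-rich trisubstituted prenyl C=C over the neopentylic, inductively deactivated vinyl group of the tertiary ether, and the buffer protects the acid-labile ether; the carbinol centre of 8 is destroyed on cleavage.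

**Step 6**
Reactants: 9 2-{5-[(2S)-5-hydroxy-7-(methoxymethoxy)-4-oxochroman-2-yl]-2-(2-methylbut-3-en-2-yloxy)phenyl}acetaldehyde
Product: 13 (2S)-5-hydroxy-7-(methoxymethoxy)-2-[7-(3-methylbut-2-en-1-yl)benzofuran-5-yl]chroman-4-one, via second Claisen dienone 10 (not isolated), via phenol aldehyde 11 (not isolated), via lactol 12 (not isolated)
Conditions: toluene, 110 °C, 6 h; then PPTS (10 mol%), 80 °C, 1 h
Reagents that add atoms: none
Why: A second aromatic Claisen [3,3] rearrangement delivers prenyl to the only free ortho carbon, the liberated phenol closes onto the neighbouring aldehyde, and mild acid dehydrates the lactol to the aromatic furan; the lactol centre disappears and C2 is untouched.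

**Step 7**
Reactants: 13 (2S)-5-hydroxy-7-(methoxymethoxy)-2-[7-(3-methylbut-2-en-1-yl)benzofuran-5-yl]chroman-4-one
Product: 14 abyssinoflavanone VI, (2S)-5,7-dihydroxy-2-[7-(3-methylbut-2-en-1-yl)benzofuran-5-yl]chroman-4-one
Conditions: conc. HCl (5 eq), MeOH, 40 °C, 2 h
Reagents that add atoms: none
Why: Acid-catalysed acetal exchange removes the MOM group; the prenyl group has no free ortho-OH to cyclise onto and the benzofuran tolerates dilute methanolic acid, and acid does not epimerise C2.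

## Compound list

1 | (2S)-naringenin, (2S)-5,7-dihydroxy-2-(4-hydroxyphenyl)chroman-4-one | Oc1ccc(cc1)[C@@H]1CC(=O)c2c(O)cc(O)cc2O1 | starting material
2 | (2S)-5-hydroxy-2-(4-hydroxyphenyl)-7-(methoxymethoxy)chroman-4-one | Oc1ccc(cc1)[C@@H]1CC(=O)c2c(O)cc(OCOC)cc2O1 | intermediate
3 | tert-butyl 2-methylbut-3-en-2-yl carbonate | CC(C)(C=C)OC(=O)OC(C)(C)C | starting material
4 | (2S)-5-hydroxy-7-(methoxymethoxy)-2-[4-(2-methylbut-3-en-2-yloxy)phenyl]chroman-4-one | C=CC(C)(C)Oc1ccc(cc1)[C@@H]1CC(=O)c2c(O)cc(OCOC)cc2O1 | intermediate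
5 | Claisen dienone (not isolated), (2S)-5-hydroxy-7-(methoxymethoxy)-2-[3-(3-methylbut-2-en-1-yl)-4-oxocyclohexa-1,5-dien-1-yl]chroman-4-one, ring sp3 centre unassigned | CC(C)=CCC1C=C(C=CC1=O)[C@@H]1CC(=O)c2c(O)cc(OCOC)cc2O1 | intermediate
6 | (2S)-5-hydroxy-2-[4-hydroxy-3-(3-methylbut-2-en-1-yl)phenyl]-7-(methoxymethoxy)chroman-4-one | CC(C)=CCc1cc(ccc1O)[C@@H]1CC(=O)c2c(O)cc(OCOC)cc2O1 | intermediate
7 | (2S)-5-hydroxy-7-(methoxymethoxy)-2-[3-(3-methylbut-2-en-1-yl)-4-(2-methylbut-3-en-2-yloxy)phenyl]chroman-4-one | CC(C)=CCc1cc(ccc1OC(C)(C)C=C)[C@@H]1CC(=O)c2c(O)cc(OCOC)cc2O1 | intermediate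
8 | vicinal diol (not isolated), (2S)-2-[3-(2,3-dihydroxy-3-methylbutyl)-4-(2-methylbut-3-en-2-yloxy)phenyl]-5-hydroxy-7-(methoxymethoxy)chroman-4-one, carbinol epimers | CC(C)(O)C(O)Cc1cc(ccc1OC(C)(C)C=C)[C@@H]1CC(=O)c2c(O)cc(OCOC)cc2O1 | intermediate
9 | 2-{5-[(2S)-5-hydroxy-7-(methoxymethoxy)-4-oxochroman-2-yl]-2-(2-methylbut-3-en-2-yloxy)phenyl}acetaldehyde | O=CCc1cc(ccc1OC(C)(C)C=C)[C@@H]1CC(=O)c2c(O)cc(OCOC)cc2O1 | intermediate
10 | second Claisen dienone (not isolated), 2-{5-[(2S)-5-hydroxy-7-(methoxymethoxy)-4-oxochroman-2-yl]-3-(3-methylbut-2-en-1-yl)-2-oxocyclohexa-4,6-dien-1-yl}acetaldehyde drawn as the 6-oxo-cyclohexa-1,3-diene bearing CH2CHO at C1 and prenyl at the sp3 C5, ring sp3 centre unassigned | CC(C)=CCC1C=C(C=C(CC=O)C1=O)[C@@H]1CC(=O)c2c(O)cc(OCOC)cc2O1 | intermediate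
11 | phenol aldehyde (not isolated), 2-{2-hydroxy-5-[(2S)-5-hydroxy-7-(methoxymethoxy)-4-oxochroman-2-yl]-3-(3-methylbut-2-en-1-yl)phenyl}acetaldehyde | CC(C)=CCc1cc(cc(CC=O)c1O)[C@@H]1CC(=O)c2c(O)cc(OCOC)cc2O1 | intermediate
12 | lactol (not isolated), (2S)-5-hydroxy-2-[2-hydroxy-7-(3-methylbut-2-en-1-yl)-2,3-dihydrobenzofuran-5-yl]-7-(methoxymethoxy)chroman-4-one, anomer mixture | CC(C)=CCc1cc(cc2CC(O)Oc12)[C@@H]1CC(=O)c2c(O)cc(OCOC)cc2O1 | intermediate
13 | (2S)-5-hydroxy-7-(methoxymethoxy)-2-[7-(3-methylbut-2-en-1-yl)benzofuran-5-yl]chroman-4-one | CC(C)=CCc1cc(cc2ccoc12)[C@@H]1CC(=O)c2c(O)cc(OCOC)cc2O1 | intermediate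
14 | abyssinoflavanone VI, (2S)-5,7-dihydroxy-2-[7-(3-methylbut-2-en-1-yl)benzofuran-5-yl]chroman-4-one | CC(C)=CCc1cc([C@@H]2CC(=O)c3c(O)cc(O)cc3O2)cc2ccoc12 | target

## Step count and risks

Total steps: 7. Longest linear sequence: 7 (fully linear from 1).

**Step 1 (mono-protection of 7-OH may give mixtures with the 4'-ether and the bis-ether).** The fallback replaces direct selection by an acetate shuffle. It sets out from 1: peracetylation (Ac2O, pyridine) gives naringenin triacetate F1. Selective removal of the most labile 7-O-acetyl (PhSH, cat. imidazole, NMP, 0 °C) gives 4',5-di-O-acetylnaringenin F2. MOMCl/i-Pr2NEt on its single free phenol gives 4',5-di-O-acetyl-7-O-MOM-naringenin F3. Brief treatment with NH3 in MeOH at 0 °C removes both acetates, and the sequence comes back to the route at 2.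

**Step 5 (OsO4 may also attack the vinyl group, or the tertiary ether may ionise).** The fallback changes the order so that only one alkene is present during dihydroxylation. It sets out from 6: OsO4 (cat.)/NMO converts the prenyl group into the diol, giving the phenol diol F4. Pd(PPh3)4 with carbonate 3 then etherifies only the phenol, because the aliphatic hydroxyls are not deprotonated. This comes back to the route at 8, now isolated, and the periodate stage of step 5 then gives 9.

**Step 6 (the arylacetaldehyde may not survive 110 °C, or the tertiary ether may be lost before it rearranges).** The fallback runs the Claisen shift before the aldehyde exists. It sets out from 8, isolated by leaving out the periodate in step 5: heating in toluene at 110 °C gives the rearranged phenol diol F5, which carries the C-prenyl group and the free phenol. NaIO4 at pH 7 then cleaves only the glycol, the resulting aldehyde closes at once, and the sequence comes back to the route at 12, which PPTS dehydrates to 13 as in step 6.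

## Further compounds

F1 | step 1 | naringenin triacetate, (2S)-5,7-diacetoxy-2-(4-acetoxyphenyl)chroman-4-one | CC(=O)Oc1ccc(cc1)[C@@H]1CC(=O)c2c(OC(C)=O)cc(OC(C)=O)cc2O1
F2 | step 1 | 4',5-di-O-acetylnaringenin, (2S)-5-acetoxy-2-(4-acetoxyphenyl)-7-hydroxychroman-4-one | CC(=O)Oc1ccc(cc1)[C@@H]1CC(=O)c2c(OC(C)=O)cc(O)cc2O1
F3 | step 1 | 4',5-di-O-acetyl-7-O-MOM-naringenin, (2S)-5-acetoxy-2-(4-acetoxyphenyl)-7-(methoxymethoxy)chroman-4-one | CC(=O)Oc1ccc(cc1)[C@@H]1CC(=O)c2c(OC(C)=O)cc(OCOC)cc2O1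
F4 | step 5 | phenol diol, (2S)-2-[3-(2,3-dihydroxy-3-methylbutyl)-4-hydroxyphenyl]-5-hydroxy-7-(methoxymethoxy)chroman-4-one, carbinol epimers | CC(C)(O)C(O)Cc1cc(ccc1O)[C@@H]1CC(=O)c2c(O)cc(OCOC)cc2O1
F5 | step 6 | rearranged phenol diol, (2S)-2-[3-(2,3-dihydroxy-3-methylbutyl)-4-hydroxy-5-(3-methylbut-2-en-1-yl)phenyl]-5-hydroxy-7-(methoxymethoxy)chroman-4-one, carbinol epimers | CC(C)=CCc1cc(cc(CC(O)C(C)(C)O)c1O)[C@@H]1CC(=O)c2c(O)cc(OCOC)cc2O1
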